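In a one-step world each electrophile costs one nucleophile, and a flask charged like the south-west run, with more nucleophile than electrophile, runs on to completion; these readings show otherwise.

| flask | electrophile | nucleophile | solid base | remark | time |
|---|---|---|---|---|---|
| south-west | 0.10 M | 0.12 M | 0.12 M | run made earlier |  |
| north-east | 0.10 M | 0.22 M | 0.12 M | run made earlier |  |
| theta | 0.10 M | 0.100 M | 0.120 M |  | 30 h |
| epsilon | 0.10 M | 0.130 M | 0.120 M |  | 30 h |
| zeta | 0.10 M | 0.170 M | 0.120 M |  | 30 h |

| run | time / h | electrophile / % | product / % |
|---|---|---|---|
| south-west | 3.00 | 73 | 35 |
| south-west | 6.00 | 56 | 44 |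
| south-west | 10.0 | 49 | 50 |
| south-west | 12.0 | 45 | 53 |
| south-west | 15.0 | 46 | 56 |
| south-west | 20.0 | 37 | 59 |
| north-east | 1.50 | 66 | 35 |
| north-east | 2.50 | 54 | 48 |
| north-east | 4.00 | 40 | 58 |
| north-east | 6.00 | 31 | 67 |
| north-east | 10.0 | 19 | 79 |
| north-east | 15.0 | 14 | 87 |
| north-east | 20.0 | 11 | 93 |

(standard deviation of a reading: 2 percentage points)

- given per volume of solution although it is solid: solid base
- at the start none of the solid base is in solution

- part of the electrophile that has reacted at the end, theta
- part of the electrophile that has reacted at the end, epsilon
- part of the electrophile that has reacted at the end, zeta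
- what raising the concentration of nucleophile from its lowest to its highest value here does to the part of the electrophile that has reacted (changes below 5 percentage points count as none) (it falls / no change / it rises)

The south-west run reads 59 % product at 20.0 h and is crawling, while the north-east run, richer in nucleophile, reads 93 %. I read this as a price of two nucleophiles per electrophile. My first way is therefore the ceiling, the nucleophile charge divided by two electrophile charges, which is 50.0 % for theta, 65.0 % for epsilon and 85.0 % for zeta; for the south-west run it is 60.0 %, close to that reading.

My second way brings in time and works with the fraction left. If the rate is k[electrophile][nucleophile] at that price, then D, [nucleophile] minus two [electrophile], stays constant, and the ratio [nucleophile]/[electrophile], taken relative to its start, is r = exp(kDt). The north-east reading at 6.00 h gives k = 1.54 M⁻¹ h⁻¹, and the south-west reading at 6.00 h gives 1.55 M⁻¹ h⁻¹. The fraction left is then −D divided by two electrophile charges minus r times the nucleophile charge, and as r vanishes this returns the ceiling. At 30 h, theta has r = 0.00998, epsilon 0.0398 and zeta 0.251, so the part reacted comes to 49.7 %, 64.1 % and 80.9 %. The two ways agree for theta and epsilon, but they part for zeta, where the ceiling cheats: it assumes r is zero, and zeta's r is larger than theta's. I commit to the second way.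

The forecast gives 55 %, 69 % and 84 %, with the trend it rises, on the ground that “each substitution releases acid that ties up a second nucleophile”; for theta it stands above my figure.

The flask gives 50.1 %, 64.2 % and 80.8 %; over the range, it rises, by 31 percentage points.

    electrophile + nucleophile → acid set free + product (k = 1.50 M⁻¹ h⁻¹)
    nucleophile + acid set free ⇌ protonated nucleophile, settled at all times (K = 54000 M⁻¹)
    acid set free + free base ⇌ salt of the base (K = 24.0 M⁻¹, k = 5.60 M⁻¹ h⁻¹)
    nucleophile + acid set free ⇌ idle adduct, settled at all times (K = 620 M⁻¹)
    solid base ⇌ free base, rate k5*(cs5 - [free base]) while solid is left; crystals form when [free base] > cs5 (solubility = 0.0820 M, k = 0.0290 h⁻¹)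

Zeta's 80.8 % against theta's 50.1 % comes mainly from the difference in the concentration of nucleophile. At 30.0 h theta stands at its ceiling of 50.0 %, with nucleophile, the limiting reagent, down to 1.13 % of its charge and 0.0482 M of protonated nucleophile present, while theta with the supply of nucleophile kept from shrinking reaches 98.9 %, which makes that shrinking a part of the reason for its shortfall. A further flask like theta, charged with 0.025 M of nucleophile, has a ceiling of 12.5 % and at 30.0 h stands above it, at 13.1 %.

All runs were generated by integration on assumed constants; noise was put on by code.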